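The route rests on disconnecting the C8–H and C9–H bonds of the (R)-ketone back to the alkene of a 2-aryloxy enone. The feature exploited is the C9=C8–C7=O unit: C8 carries the ether oxygen to the allyl-bearing 2,6-dimethoxyphenyl ring and is alpha to the C7 carbonyl on the 3,4,5-trimethoxyphenyl ring, making this the only electron-poor alkene beside the isolated allyl C=C. An ene-reductase adds hydride to C9 and a proton to the Si face of C8, creating (8R) in one operation without touching the allyl group. The precursor, a terminal-methylene aryl vinyl ketone, comes in two steps from methoxyeugenol, a phenacyl bromide and formaldehyde; chelation-controlled reduction then sets C7.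

Key step: step 3

Remarks on the chemistry:
- Atoms are numbered as in 8-O-4' neolignans: C7 is the benzylic carbinol carbon, C8 the ether-bearing methine, C9 the methyl carbon.
- The target SMILES corresponds to (7S,8R), the erythro diastereomer, i.e. (1S,2R)-2-(4-allyl-2,6-dimethoxyphenoxy)-1-(3,4,5-trimethoxyphenyl)propan-1-ol.
- Formaldehyde is charged as paraformaldehyde.

Step 1
Reactants: 1 4-allyl-2,6-dimethoxyphenol; 2 2-bromo-1-(3,4,5-trimethoxyphenyl)ethan-1-one
Product: 3 2-(4-allyl-2,6-dimethoxyphenoxy)-1-(3,4,5-trimethoxyphenyl)ethan-1-one
Conditions: K2CO3, acetone, reflux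
Reagents that add atoms: none
Why: Williamson ether synthesis, in which the phenoxide of 1 displaces bromide from the very SN2-reactive primary alpha-bromo ketone 2 under carbonate conditions too mild to move the allyl double bond into conjugation.

Step 2
Reactants: 3 2-(4-allyl-2,6-dimethoxyphenoxy)-1-(3,4,5-trimethoxyphenyl)ethan-1-one; 4 formaldehyde
Product: 6 2-(4-allyl-2,6-dimethoxyphenoxy)-1-(3,4,5-trimethoxyphenyl)prop-2-en-1-one, via Mannich base 5 (not isolated)
Conditions: (CH2O)n, i-Pr2NH·TFA (1 equiv), TFA (10 mol%), THF, reflux
Reagents that add atoms: none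
Why: Mannich-type alpha-methylenation, in which the enol of 3 (one enolisable position only) is aminomethylated by the iminium from formaldehyde and the amine salt and the beta-amino ketone loses diisopropylamine by E1cB elimination, giving an enone without alpha-hydrogen that cannot react a second time.

Step 3
Reactants: 6 2-(4-allyl-2,6-dimethoxyphenoxy)-1-(3,4,5-trimethoxyphenyl)prop-2-en-1-one
Product: 7 (R)-2-(4-allyl-2,6-dimethoxyphenoxy)-1-(3,4,5-trimethoxyphenyl)propan-1-one
Conditions: purified ene-reductase (Old Yellow Enzyme family, chosen from a panel for the R product), NADP+ (cat.), D-glucose, glucose dehydrogenase, potassium phosphate buffer pH 7.0, DMSO (10% v/v), 30 °C; MTBE extraction, crude used at once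
Reagents that add atoms: none
Why: The enone carbonyl is held by the conserved pair of hydrogen-bond donors above the reduced flavin, which polarises C9=C8 so that flavin N5 passes hydride to the terminal C9 while the active-site tyrosine protonates C8 from the opposite face, the flavin being re-reduced by NADPH from the glucose/glucose dehydrogenase cycle. The closest known reaction type is the ene-reductase reduction of alpha-substituted enones, including alpha-alkoxy and alpha-methylene ketones, where the alpha stereocentre arises in the protonation event. No ring is closed. The one new stereocentre, C8, is under enzyme control: the binding orientation decides which face of C8 meets the tyrosine, and the enzyme kept from the screen is the one that protonates the Si face (priorities OAr > C7 > C9), which gives R. The step needs chemoselectivity for the conjugated alkene over the allyl C=C and the C7 carbonyl, secured because only a carbonyl-activated alkene accepts flavin hydride and these enzymes do not reduce carbonyl groups, while the terminal CH2 leaves no E/Z question. The enolisable alpha-aryloxy ketone should keep its configuration if the buffer is neutral and free of thiols and amines, the run is short, and the product is extracted promptly.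

Step 4
Reactants: 7 (R)-2-(4-allyl-2,6-dimethoxyphenoxy)-1-(3,4,5-trimethoxyphenyl)propan-1-one
Product: 8 (1S,2R)-2-(4-allyl-2,6-dimethoxyphenoxy)-1-(3,4,5-trimethoxyphenyl)propan-1-ol
Conditions: Zn(BH4)2 (freshly made from ZnCl2 and NaBH4), Et2O, −30 to 0 °C; aq. NH4Cl
Reagents that add atoms: none
Why: Chelation-controlled (Cram chelate) hydride reduction, in which Zn(II) ties the C7 carbonyl oxygen to the C8 aryloxy oxygen in a five-membered ring so that hydride enters C7 from the side of the C8 hydrogen and not the C8 methyl, which from the (8R)-ketone should give the (7S) carbinol, i.e. the erythro (7S,8R) product, while the neutral reagent at low temperature leaves C8 and the allyl group alone.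

Compound list
1 | 4-allyl-2,6-dimethoxyphenol (methoxyeugenol) | C=CCc1cc(OC)c(O)c(OC)c1 | starting material
2 | 2-bromo-1-(3,4,5-trimethoxyphenyl)ethan-1-one | O=C(CBr)c1cc(OC)c(OC)c(OC)c1 | starting material
3 | 2-(4-allyl-2,6-dimethoxyphenoxy)-1-(3,4,5-trimethoxyphenyl)ethan-1-one | C=CCc1cc(OC)c(OCC(=O)c2cc(OC)c(OC)c(OC)c2)c(OC)c1 | intermediate
4 | formaldehyde (used as paraformaldehyde) | C=O | starting material
5 | 2-(4-allyl-2,6-dimethoxyphenoxy)-3-(diisopropylamino)-1-(3,4,5-trimethoxyphenyl)propan-1-one (racemic Mannich base, not isolated) | C=CCc1cc(OC)c(OC(CN(C(C)C)C(C)C)C(=O)c2cc(OC)c(OC)c(OC)c2)c(OC)c1 | intermediate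
6 | 2-(4-allyl-2,6-dimethoxyphenoxy)-1-(3,4,5-trimethoxyphenyl)prop-2-en-1-one | C=CCc1cc(OC)c(OC(=C)C(=O)c2cc(OC)c(OC)c(OC)c2)c(OC)c1 | intermediate
7 | (R)-2-(4-allyl-2,6-dimethoxyphenoxy)-1-(3,4,5-trimethoxyphenyl)propan-1-one | C=CCc1cc(OC)c(O[C@H](C)C(=O)c2cc(OC)c(OC)c(OC)c2)c(OC)c1 | intermediate
8 | (1S,2R)-2-(4-allyl-2,6-dimethoxyphenoxy)-1-(3,4,5-trimethoxyphenyl)propan-1-ol (erythro, 7S,8R) | C=CCc1cc(OC)c(O[C@H](C)[C@@H](O)c2cc(OC)c(OC)c(OC)c2)c(OC)c1 | target

Total step count: 4
Longest linear sequence: 4 steps

Steps most likely to fail

Step 3. The bulky diaryl enone may be poorly accepted or poorly soluble, so conversion may stall. Facial selectivity in the C8 protonation may be insufficient with every enzyme of the panel. The product may also racemise by enolisation during a long incubation. Fallback, a chiral-pool route that sets out from 1 and returns at 7: Mitsunobu reaction of 1 with ethyl (S)-lactate (PPh3, DIAD, THF, 0 °C to rt) should proceed with inversion to ethyl (R)-2-(4-allyl-2,6-dimethoxyphenoxy)propanoate F1. Aminolysis with N,O-dimethylhydroxylamine hydrochloride and i-PrMgCl (THF, −20 °C) should give the Weinreb amide (R)-2-(4-allyl-2,6-dimethoxyphenoxy)-N-methoxy-N-methylpropanamide F2. Addition of commercial 3,4,5-trimethoxyphenylmagnesium bromide (THF, −20 to 0 °C) should stop at the chelated tetrahedral adduct and release the (R)-ketone 7 on work-up.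

Step 2. Aminomethylation may be incomplete or the elimination may stall at the Mannich base, and the captodative enone may oligomerise under heating. Fallback, which separates C–C bond formation from elimination and sets out from 3 and returns at 6: base-catalysed hydroxymethylation with paraformaldehyde (cat. K2CO3, EtOH/acetone, rt, about one equivalent of formaldehyde) should give 2-(4-allyl-2,6-dimethoxyphenoxy)-3-hydroxy-1-(3,4,5-trimethoxyphenyl)propan-1-one F3. Mesylation (MsCl, Et3N, CH2Cl2, 0 °C) should give 2-(4-allyl-2,6-dimethoxyphenoxy)-3-(methanesulfonyloxy)-1-(3,4,5-trimethoxyphenyl)propan-1-one F4. Treatment with DBU at 0 °C should then eliminate the mesylate to the enone 6 under cold, non-acidic conditions.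

Step 4. The aryl ether oxygen, flanked by two methoxy groups, may chelate zinc only weakly, so facial selectivity at C7 may erode towards the threo diastereomer. Slow hydroboration of the allyl group is possible on long exposure. Fallback, catalyst control in place of chelate control, from 7 directly to 8: Noyori–Ikariya asymmetric transfer hydrogenation with RuCl[(R,R)-TsDPEN](p-cymene) in HCO2H/Et3N at rt. The catalyst enantiomer fixes the face of hydride delivery to the aryl ketone, and the (R,R) catalyst should give the (7S) carbinol. It should not reduce the isolated alkene. No compound beyond the list arises (entry F0).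

Further compounds
F1 | step 3 | ethyl (R)-2-(4-allyl-2,6-dimethoxyphenoxy)propanoate | C=CCc1cc(OC)c(O[C@H](C)C(=O)OCC)c(OC)c1
F2 | step 3 | (R)-2-(4-allyl-2,6-dimethoxyphenoxy)-N-methoxy-N-methylpropanamide | C=CCc1cc(OC)c(O[C@H](C)C(=O)N(C)OC)c(OC)c1
F3 | step 2 | 2-(4-allyl-2,6-dimethoxyphenoxy)-3-hydroxy-1-(3,4,5-trimethoxyphenyl)propan-1-one (racemic) | C=CCc1cc(OC)c(OC(CO)C(=O)c2cc(OC)c(OC)c(OC)c2)c(OC)c1
F4 | step 2 | 2-(4-allyl-2,6-dimethoxyphenoxy)-3-(methanesulfonyloxy)-1-(3,4,5-trimethoxyphenyl)propan-1-one (racemic) | C=CCc1cc(OC)c(OC(COS(C)(=O)=O)C(=O)c2cc(OC)c(OC)c(OC)c2)c(OC)c1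
F0 | step 4 | none | none
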